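The earlier runs and the new flask come from a simulation on assumed constants; scatter was added.

Watch what is left.

| flask | Q | L | time |
|---|---|---|---|
| winter | 0.300 M | 6.00 × 10⁻⁴ M |  |
| summer | 0.300 M | 0.00180 M |  |
| autumn | 0.600 M | 6.00 × 10⁻⁴ M |  |
| midnight | 0.150 M | 6.00 × 10⁻⁴ M | 17 min |

| run | time / min | [G] / M |
|---|---|---|
| winter run | 0.97 | 0.0116 |
| winter run | 2.9 | 0.0338 |
| winter run | 5.6 | 0.0599 |
| winter run | 8.9 | 0.0899 |
| winter run | 13 | 0.1192 |
| winter run | 17 | 0.1447 |
| summer run | 0.97 | 0.0335 |
| summer run | 2.9 | 0.0902 |
| summer run | 5.6 | 0.1472 |
| summer run | 8.9 | 0.1963 |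
| summer run | 13 | 0.2339 |
| summer run | 17 | 0.2550 |
| autumn run | 0.97 | 0.0234 |
| autumn run | 2.9 | 0.0657 |
| autumn run | 5.6 | 0.1169 |
| autumn run | 8.9 | 0.1712 |
| autumn run | 13 | 0.2269 |
| autumn run | 17 | 0.2719 |

(scatter of a reading: 9 × 10⁻⁴ M)

- how the opening rate goes with [Q] round the charge of the winter run: the exponent of the rate at two percent of Q gone to G (one fixed amount of G, the same in the runs compared)
- how the opening rate goes with [L] round the charge of the winter run: the exponent of the rate at two percent of Q gone to G
- G in the midnight run at 17 min, as a share of the Q charged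

- Overall: Q -> G, with L as catalyst.
- Constant volume, constant temperature.
- An order is taken over about fifteen percent of the charge, up and down.

1. Let c be the Q charged and F = 1 − [G]/c the share of the charge not yet G. If [Q] did not move the rate, the autumn run, with twice the charge of the winter run, would have the same G early on. Its share made at 2.9 min would then be half of the winter share.

2. It stands far from that: the autumn run has made 10.9% and the winter run 11.3%. As a reading, the G ratio gives an order in Q of 0.959.

3. So I treat Q as pseudo-first-order at fixed L. F then falls as an exponential whatever c is, and one number carries a run: the fraction-left constant k = ln(1/F)/t. The last winter reading gives 0.03873 min⁻¹.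

4. At 2.9 min, ln(1/F) in the summer run over that in the winter run is 2.99, with 3.00 times the L, so I read an order in L of 0.998.

5. The last autumn reading gives 0.03551 min⁻¹, lower than the winter k. The midnight charge lies below the winter charge by half the autumn–winter step, so I add half that gap: 0.04034 min⁻¹. My midnight share is 49.6%.

6. The forecast gives 0.96 (0.88 to 1.03) for the order in Q, 1 (0.94 to 1.06) for the order in L and 49.2% (47.8% to 50.6%) for the midnight share. Of the fall in its apparent k it says: “The sag follows G rather than time”. My share is higher than its share.

The midnight run gives 49.0%. Round the winter charge, the opening orders are 1.0 in Q and 1.0 in L.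

    L + Q → G + L (69.00 L mol⁻¹ min⁻¹)
    2 Q → Jo (0.01668 L mol⁻¹ min⁻¹)

G comes to half the Q charged later in the autumn run, at 20.1 min, than in the winter run, at 18.3 min. Back from the midnight share, k is 0.03966 min⁻¹, lower than my 0.0403 min⁻¹. The summer run has the winter charge of Q, so 0.0387 min⁻¹ scaled by its L puts half at 5.97 min, and the summer run reaches half at 5.75 min.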